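**Retrosynthetic overview**

1. The target comes from a tricyclic 1,5-ether 12,6-lactone with a C4=C15 methylene group by three late operations: C14 oxidation, C8 methacrylation and convex-face epoxidation of C4=C15 (the spiro-oxirane is the last ring made).
2. The tricycle comes in one flask from an acyclic chain that carries a Z-vinyl iodide, an aldehyde, a cis-vinyl epoxide and a methyl acrylate. Ni/Cr coupling forms C1–C10 (ten-membered carbocycle), the C1 oxygen then opens the epoxide at C5 across the ring (oxane), and the freed C6 oxygen lactonises onto C12 (γ-lactone).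
3. Enabling feature: the C1 carbonyl oxygen is 1,5-related to C5 (O–C1–C2–C3–C4–C5 becomes the oxane); C5 is both the proximal and the allylic (C4=C15) epoxide carbon; the Z C9=C10–I unit holds C10 cis to C8 for ten-ring closure; the C6 oxygen is γ to the C12 ester.
4. The acyclic chain comes from γ-chloroallylboration and oxirane closure (C5–C6) on an aldehyde made by an auxiliary-controlled anti-aldol (C7–C8) between an itaconate-derived thioimide and a Z-3-iodo-enal; the C1–C5/C15 piece comes from carbomagnesiation of propargyl alcohol.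

Key step: step 14

Remark: carbons are numbered as in germacranolides (ring C1–C10, C11–C13 the lactone unit on C7, C14 on C10, C15 on C4); the facial senses given for the thioimide aldol and the Ipc2B chloroallylation follow the accepted closed transition-state models, and the antipodal auxiliary or borane would be used if either proved reversed.

**Route**

Step 1
Reactants: 1 but-2-yne-1,4-diol
Product: 2 4-(tert-butyldimethylsilyloxy)but-2-yn-1-ol
Conditions: TBSCl, imidazole, THF, 0 °C (diol in threefold excess)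
Reagents that add atoms: tert-butyldimethylsilyl chloride, CC(C)(C)[Si](C)(C)Cl
Why: Statistical O-silylation of a symmetrical diol used in excess should give mainly the mono-ether; no stereocentre is involved.

Step 2
Reactants: 2 4-(tert-butyldimethylsilyloxy)but-2-yn-1-ol
Product: 4 (Z)-4-(tert-butyldimethylsilyloxy)-3-iodobut-2-en-1-ol, via cyclic alkenylalanate 3 (not isolated)
Conditions: NaAlH2(OCH2CH2OCH3)2, THF, 0 °C → rt; then I2, THF, −78 °C
Reagents that add atoms: iodine, II
Why: Hydroxyl-directed trans-hydroalumination of the propargylic alcohol places aluminium on the distal alkyne carbon, and iodinolysis with retention should give the Z-vinyl iodide (CH2OH cis to I) that later fixes the ring-cis C9=C10 geometry.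

Step 3
Reactants: 4 (Z)-4-(tert-butyldimethylsilyloxy)-3-iodobut-2-en-1-ol
Product: 5 (Z)-4-(tert-butyldimethylsilyloxy)-3-iodobut-2-enal
Conditions: MnO2, CH2Cl2, rt
Reagents that add atoms: none
Why: Heterogeneous MnO2 oxidation of an allylic alcohol is neutral and should keep the Z geometry.

Step 4
Reactants: 6 dimethyl itaconate
Product: 7 3-(methoxycarbonyl)but-3-enoic acid
Conditions: LiOH (1.0 equiv), THF–H2O, 0 °C; then aq. HCl
Reagents that add atoms: lithium hydroxide, [Li+].[OH-]
Why: In this saponification the non-conjugated ester is the more electrophilic one and should be hydrolysed first, leaving the acrylate ester.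

Step 5
Reactants: 7 3-(methoxycarbonyl)but-3-enoic acid; 8 (R)-4-benzyl-1,3-thiazolidine-2-thione
Product: 9 methyl 4-[(4R)-4-benzyl-2-thioxo-1,3-thiazolidin-3-yl]-2-methylidene-4-oxobutanoate
Conditions: EDC·HCl, DMAP (cat.), CH2Cl2, 0 °C
Reagents that add atoms: none
Why: Carbodiimide-mediated (Steglich-type) N-acylation at low temperature should attach the auxiliary without moving the double bond into conjugation.

Step 6
Reactants: 9 the N-acylthiazolidinethione; 5 (Z)-4-(tert-butyldimethylsilyloxy)-3-iodobut-2-enal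
Product: 11 methyl 2-[(2R,3S,4Z)-1-[(4R)-4-benzyl-2-thioxo-1,3-thiazolidin-3-yl]-6-(tert-butyldimethylsilyloxy)-3-hydroxy-5-iodo-1-oxohex-4-en-2-yl]prop-2-enoate, via trimethylsilyl ether 10 (not isolated)
Conditions: MgBr2·OEt2 (10 mol%), Et3N, TMSCl, EtOAc, rt; then 1 M HCl–THF, 0 °C
Reagents that add atoms: none
Why: In this magnesium-halide-catalysed direct anti-aldol of an N-acylthiazolidinethione (soft enolisation, silyl trapping of the aldolate), the Z-enolate should be attacked on the face away from benzyl in the non-chelated conformer, which sets C7, and the anti topology sets C8.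

Step 7
Reactants: 11 the anti-aldol adduct
Product: 12 methyl 2-[(2R,3S,4Z)-1-[(4R)-4-benzyl-2-thioxo-1,3-thiazolidin-3-yl]-3,6-bis(tert-butyldimethylsilyloxy)-5-iodo-1-oxohex-4-en-2-yl]prop-2-enoate
Conditions: TBSOTf, 2,6-lutidine, CH2Cl2, −78 °C
Reagents that add atoms: tert-butyldimethylsilyl triflate, CC(C)(C)[Si](C)(C)OS(=O)(=O)C(F)(F)F
Why: Silylation of the secondary alcohol blocks retro-aldol cleavage and lactonisation of O8 onto C12; no stereocentre is touched.

Step 8
Reactants: 12 the silylated thioimide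
Product: 13 methyl 2-[(2R,3S,4Z)-3,6-bis(tert-butyldimethylsilyloxy)-5-iodo-1-oxohex-4-en-2-yl]prop-2-enoate
Conditions: i-Bu2AlH, CH2Cl2, −78 °C
Reagents that add atoms: none
Why: Partial reduction of the activated thioimide through a stable tetrahedral aluminate should stop at the aldehyde, release the auxiliary and spare the less electrophilic acrylate ester; the aldehyde is used at once because its α-hydrogen is acidic.

Step 9
Reactants: 14 3-bromopropan-1-ol
Product: 15 (3-bromopropoxy)triethylsilane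
Conditions: TESCl, imidazole, CH2Cl2, 0 °C
Reagents that add atoms: chlorotriethylsilane, CC[Si](CC)(CC)Cl
Why: Routine O-silylation; the triethylsilyl ether is chosen because it can later be oxidised directly to the aldehyde.

Step 10
Reactants: 15 (3-bromopropoxy)triethylsilane; 16 prop-2-yn-1-ol
Product: 18 2-[3-(triethylsilyloxy)propyl]prop-2-en-1-ol, via Grignard reagent 17 (not isolated)
Conditions: Mg, THF; then 16, CuI (10 mol%), THF–Et2O, −10 °C → rt; aq. NH4Cl
Reagents that add atoms: none
Why: CuI-catalysed anti-carbomagnesiation of the magnesium alkoxide of propargyl alcohol delivers the alkyl group to the internal alkyne carbon, and protonation of the cyclic alkenylmagnesium should give the 2-substituted allyl alcohol.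

Step 11
Reactants: 18 2-[3-(triethylsilyloxy)propyl]prop-2-en-1-ol
Product: 19 2-(chloromethyl)-5-(triethylsilyloxy)pent-1-ene
Conditions: NCS, PPh3, THF, 0 °C
Reagents that add atoms: N-chlorosuccinimide, ClN1C(=O)CCC1=O
Why: Appel-type chlorination through the alkoxyphosphonium ion is acid-free, and direct and allylic displacement give the same chloride.

Step 12
Reactants: 19 2-(chloromethyl)-5-(triethylsilyloxy)pent-1-ene; 13 the aldehyde
Product: 22 methyl 2-[(1S,2S,3Z)-2,5-bis(tert-butyldimethylsilyloxy)-4-iodo-1-{(2S,3R)-3-[5-(triethylsilyloxy)pent-1-en-2-yl]oxiran-2-yl}pent-3-en-1-yl]prop-2-enoate, via chloroallylborane 20 (not isolated), via syn-chlorohydrin 21 (not isolated)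
Conditions: (+)-Ipc2BOMe, LiN(c-C6H11)2, Et2O, −95 °C; BF3·OEt2; then 13, −95 °C; HOCH2CH2NH2; then DBU, CH2Cl2, 0 °C → rt
Reagents that add atoms: none
Why: This is a γ-chloroallylboration through a closed chair transition state: the reagent with Cl cis to CH2B should give the syn chlorohydrin, the Ipc2B group from (−)-α-pinene should select the aldehyde face that makes C6 (by analogy with Ipc2B-allylation), and base then closes the oxirane by Williamson displacement with inversion at C5 to give the cis-vinyl epoxide.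

Step 13
Reactants: 22 the cis-vinyl epoxide triethylsilyl ether
Product: 23 methyl 2-[(1S,2S,3Z)-2,5-bis(tert-butyldimethylsilyloxy)-4-iodo-1-{(2S,3R)-3-(5-oxopent-1-en-2-yl)oxiran-2-yl}pent-3-en-1-yl]prop-2-enoate
Conditions: (COCl)2, DMSO, CH2Cl2, −78 → −40 °C; Et3N, −78 → 0 °C
Reagents that add atoms: none
Why: Swern conditions cleave a primary triethylsilyl ether and oxidise it in the same flask while TBS ethers survive, so the free C1 alcohol, which would attack the vinyl epoxide, is never present.

Step 14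
Reactants: 23 the acyclic aldehyde
Product: 26 (1R,5S,6S,7S,8R,9Z)-8,14-bis(tert-butyldimethylsilyloxy)-1,5-epoxygermacra-4(15),9,11(13)-trien-12,6-olide, via ten-membered epoxy alcohol 24 (not isolated), via oxane hydroxy ester 25 (not isolated)
Conditions: CrCl2 (excess), NiCl2 (1 mol%), THF–DMF (4:1), rt, slow addition (final 2 mM); then PPTS, 40 °C, same flask
Reagents that add atoms: none
Why: Zerovalent nickel inserts into the C10–I bond and transmetalation gives an alkenyl–trivalent-chromium species that adds to the C1 aldehyde (Nozaki–Hiyama–Kishi macrocyclisation, 10-exo-trig), forming C1–C10 and the ten-membered carbocycle. On protonation with PPTS the C1 hydroxyl opens the cis-epoxide at C5 across the ring (6-exo-tet, SN2; closest known type: acid-promoted cyclisation of hydroxy vinyl epoxides), forming O–C5 and the oxane, and the C6 hydroxyl so released closes the γ-lactone onto the C12 ester (5-exo-trig). C1 should be set in the carbonyl addition by allylic 1,3-strain across the Z C9=C10 bond: C8–H and C1–H lie in the alkene plane, the chain carbons C7 and C2 must leave on the same face to close the ring, and O8 and O1 point to the other face, which is the (1R) arrangement. C5 is set stereospecifically by inversion at the epoxide carbon, and C6 keeps its oxygen and configuration. Regioselectivity for C5 over C6 or the allylic terminus C15 rests on C5 being both the proximal and the allylic epoxide carbon, so only the six-membered ring can form, and a (1S)-alkoxide cannot reach the rear of C5, so only the correct epimer enters the tricycle. Chemoselectivity requires nickel to activate the vinyl iodide and not the vinyl epoxide, which the much faster insertion into C–I at 1 mol% NiCl2 should secure, and lactonisation can only involve O6 because O8 is silylated.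

Step 15
Reactants: 26 the tricyclic bis-silyl ether
Product: 27 (1R,5S,6S,7R,8R,9Z)-8,14-dihydroxy-1,5-epoxygermacra-4(15),9,11(13)-trien-12,6-olide
Conditions: HF·pyridine, pyridine, THF, 0 °C → rt
Reagents that add atoms: none
Why: Buffered fluoride desilylation removes both TBS groups without base, so the 12,6-lactone should not migrate to O8.

Step 16
Reactants: 27 the diol
Product: 28 (1R,5S,6S,7R,8R,9E)-8-hydroxy-14-oxo-1,5-epoxygermacra-4(15),9,11(13)-trien-12,6-olide
Conditions: TEMPO (cat.), PhI(OAc)2, CH2Cl2, rt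
Reagents that add atoms: none
Why: Oxoammonium oxidation is selective for the primary allylic alcohol over the hindered secondary one and should give the enal with the ring-cis alkene intact.

Step 17
Reactants: 28 the hydroxy enal
Product: 29 (1R,5S,6S,7R,8R,9E)-8-(2-methylprop-2-enoyloxy)-14-oxo-1,5-epoxygermacra-4(15),9,11(13)-trien-12,6-olide
Conditions: methacrylic anhydride, DMAP (cat.), Et3N, CH2Cl2, 0 °C
Reagents that add atoms: methacrylic anhydride, C=C(C)C(=O)OC(=O)C(C)=C
Why: DMAP-catalysed acylation of the only hydroxyl; the short, cold reaction should avoid base-induced translactonisation.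

Step 18
Reactants: 29 the methacrylate
Product: 30 (1R,4R,5R,6S,7R,8R,9E)-1,5:4,15-diepoxy-8-(2-methylprop-2-enoyloxy)-14-oxogermacra-9,11(13)-dien-12,6-olide (target, CNP0257628.1)
Conditions: DMDO, acetone–CH2Cl2, −20 → 0 °C
Reagents that add atoms: dimethyldioxirane, CC1(C)OO1
Why: The dioxirane should epoxidise only the electron-rich C4=C15 bond (enal, acrylate and methylene lactone are electron-poor) from the convex face of the oxane, anti to the axial C5–C6 bond of the carbocyclic bridge, which gives the (4R) spiro-oxirane.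

**Compound list**

1 | but-2-yne-1,4-diol | OCC#CCO | starting material
2 | 4-(tert-butyldimethylsilyloxy)but-2-yn-1-ol | OCC#CCO[Si](C)(C)C(C)(C)C | intermediate
3 | cyclic sodium alkenylalanate of 2 (Al on C10, chelated by O8, two 2-methoxyethoxy ligands) | [Na+].COCCO[Al-]1(OCCOC)OCC=C1CO[Si](C)(C)C(C)(C)C | intermediate
4 | (Z)-4-(tert-butyldimethylsilyloxy)-3-iodobut-2-en-1-ol | OC/C=C(\I)CO[Si](C)(C)C(C)(C)C | intermediate
5 | (Z)-4-(tert-butyldimethylsilyloxy)-3-iodobut-2-enal | O=C/C=C(\I)CO[Si](C)(C)C(C)(C)C | intermediate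
6 | dimethyl itaconate | COC(=O)CC(=C)C(=O)OC | starting material
7 | 3-(methoxycarbonyl)but-3-enoic acid | OC(=O)CC(=C)C(=O)OC | intermediate
8 | (R)-4-benzyl-1,3-thiazolidine-2-thione | S=C1SC[C@@H](Cc2ccccc2)N1 | starting material
9 | methyl 4-[(4R)-4-benzyl-2-thioxo-1,3-thiazolidin-3-yl]-2-methylidene-4-oxobutanoate | COC(=O)C(=C)CC(=O)N1[C@H](Cc2ccccc2)CSC1=S | intermediate
10 | trimethylsilyl ether of 11 | C[Si](C)(C)O[C@@H]([C@@H](C(=C)C(=O)OC)C(=O)N1[C@H](Cc2ccccc2)CSC1=S)/C=C(\I)CO[Si](C)(C)C(C)(C)C | intermediate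
11 | methyl 2-[(2R,3S,4Z)-1-[(4R)-4-benzyl-2-thioxo-1,3-thiazolidin-3-yl]-6-(tert-butyldimethylsilyloxy)-3-hydroxy-5-iodo-1-oxohex-4-en-2-yl]prop-2-enoate (7,8-anti) | O[C@@H]([C@@H](C(=C)C(=O)OC)C(=O)N1[C@H](Cc2ccccc2)CSC1=S)/C=C(\I)CO[Si](C)(C)C(C)(C)C | intermediate
12 | 3-O-tert-butyldimethylsilyl ether of 11 | CC(C)(C)[Si](C)(C)O[C@@H]([C@@H](C(=C)C(=O)OC)C(=O)N1[C@H](Cc2ccccc2)CSC1=S)/C=C(\I)CO[Si](C)(C)C(C)(C)C | intermediate
13 | methyl 2-[(2R,3S,4Z)-3,6-bis(tert-butyldimethylsilyloxy)-5-iodo-1-oxohex-4-en-2-yl]prop-2-enoate | O=C[C@H](C(=C)C(=O)OC)[C@H](O[Si](C)(C)C(C)(C)C)/C=C(\I)CO[Si](C)(C)C(C)(C)C | intermediate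
14 | 3-bromopropan-1-ol | OCCCBr | starting material
15 | (3-bromopropoxy)triethylsilane | CC[Si](CC)(CC)OCCCBr | intermediate
16 | prop-2-yn-1-ol | C#CCO | starting material
17 | [3-(triethylsilyloxy)propyl]magnesium bromide | CC[Si](CC)(CC)OCCC[Mg]Br | intermediate
18 | 2-[3-(triethylsilyloxy)propyl]prop-2-en-1-ol | OCC(=C)CCCO[Si](CC)(CC)CC | intermediate
19 | 2-(chloromethyl)-5-(triethylsilyloxy)pent-1-ene | ClCC(=C)CCCO[Si](CC)(CC)CC | intermediate
20 | B-[(E)-3-chloro-2-[3-(triethylsilyloxy)propyl]prop-2-enyl]diisopinocampheylborane (Cl cis to CH2B; Ipc from (−)-α-pinene) | Cl/C=C(/CCCO[Si](CC)(CC)CC)CB([C@H]1C[C@H]2C[C@@H]([C@@H]1C)C2(C)C)[C@H]1C[C@H]2C[C@@H]([C@@H]1C)C2(C)C | intermediate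
21 | syn-chlorohydrin: open chain with C5–Cl and C6–OH, (5S,6S,7S,8S,9Z) in target numbering | CC[Si](CC)(CC)OCCCC(=C)[C@H](Cl)[C@@H](O)[C@H](C(=C)C(=O)OC)[C@H](O[Si](C)(C)C(C)(C)C)/C=C(\I)CO[Si](C)(C)C(C)(C)C | intermediate
22 | methyl 2-[(1S,2S,3Z)-2,5-bis(tert-butyldimethylsilyloxy)-4-iodo-1-{(2S,3R)-3-[5-(triethylsilyloxy)pent-1-en-2-yl]oxiran-2-yl}pent-3-en-1-yl]prop-2-enoate (cis-epoxide) | CC[Si](CC)(CC)OCCCC(=C)[C@H]1O[C@H]1[C@H](C(=C)C(=O)OC)[C@H](O[Si](C)(C)C(C)(C)C)/C=C(\I)CO[Si](C)(C)C(C)(C)C | intermediate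
23 | methyl 2-[(1S,2S,3Z)-2,5-bis(tert-butyldimethylsilyloxy)-4-iodo-1-{(2S,3R)-3-(5-oxopent-1-en-2-yl)oxiran-2-yl}pent-3-en-1-yl]prop-2-enoate | O=CCCC(=C)[C@H]1O[C@H]1[C@H](C(=C)C(=O)OC)[C@H](O[Si](C)(C)C(C)(C)C)/C=C(\I)CO[Si](C)(C)C(C)(C)C | intermediate
24 | methyl (1R,5R,6S,7S,8R,9Z)-8,14-bis(tert-butyldimethylsilyloxy)-5,6-epoxy-1-hydroxygermacra-4(15),9,11(13)-trien-12-oate (formed as its chromium alkoxide) | O[C@@H]1CCC(=C)[C@H]2O[C@H]2[C@H](C(=C)C(=O)OC)[C@H](O[Si](C)(C)C(C)(C)C)/C=C1/CO[Si](C)(C)C(C)(C)C | intermediate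
25 | methyl (1R,5S,6S,7S,8R,9Z)-8,14-bis(tert-butyldimethylsilyloxy)-1,5-epoxy-6-hydroxygermacra-4(15),9,11(13)-trien-12-oate | CC(C)(C)[Si](C)(C)O[C@@H]1/C=C(/CO[Si](C)(C)C(C)(C)C)[C@H]2CCC(=C)[C@H](O2)[C@@H](O)[C@@H]1C(=C)C(=O)OC | intermediate
26 | (1R,5S,6S,7S,8R,9Z)-8,14-bis(tert-butyldimethylsilyloxy)-1,5-epoxygermacra-4(15),9,11(13)-trien-12,6-olide | CC(C)(C)[Si](C)(C)O[C@@H]1/C=C(/CO[Si](C)(C)C(C)(C)C)[C@H]2CCC(=C)[C@H](O2)[C@H]2OC(=O)C(=C)[C@@H]21 | intermediate
27 | (1R,5S,6S,7R,8R,9Z)-8,14-dihydroxy-1,5-epoxygermacra-4(15),9,11(13)-trien-12,6-olide | O[C@@H]1/C=C(/CO)[C@H]2CCC(=C)[C@H](O2)[C@H]2OC(=O)C(=C)[C@@H]21 | intermediate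
28 | (1R,5S,6S,7R,8R,9E)-8-hydroxy-14-oxo-1,5-epoxygermacra-4(15),9,11(13)-trien-12,6-olide | O[C@@H]1/C=C(/C=O)[C@H]2CCC(=C)[C@H](O2)[C@H]2OC(=O)C(=C)[C@@H]21 | intermediate
29 | (1R,5S,6S,7R,8R,9E)-8-(2-methylprop-2-enoyloxy)-14-oxo-1,5-epoxygermacra-4(15),9,11(13)-trien-12,6-olide | C=C(C)C(=O)O[C@@H]1/C=C(/C=O)[C@H]2CCC(=C)[C@H](O2)[C@H]2OC(=O)C(=C)[C@@H]21 | intermediate
30 | (1R,4R,5R,6S,7R,8R,9E)-1,5:4,15-diepoxy-8-(2-methylprop-2-enoyloxy)-14-oxogermacra-9,11(13)-dien-12,6-olide | C=C(C)C(=O)O[C@@H]1/C=C(/C=O)[C@H]2CC[C@@]3(CO3)[C@H](O2)[C@H]2OC(=O)C(=C)[C@@H]21 | target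

**Step count and risks**

Total step count: 18.
Longest linear sequence: 13 steps (steps 1, 2, 3, 6, 7, 8, 12, 13, 14, 15, 16, 17, 18; compounds 1 → 30).

Steps most likely to fail:

Step 14. The Ni/Cr addition may show poor facial selectivity at C1, so that part of the material is locked as a (1S)-alkoxide that cannot reach the rear of C5; low-valent nickel may also attack the vinyl epoxide before the iodide is consumed. The fallback sets out from 23 and returns at 26. The Ni/Cr macrocyclisation would be run alone and worked up without acid, giving alcohol 24 together with its C1 epimer, methyl (1S,5R,6S,7S,8R,9Z)-8,14-bis(tert-butyldimethylsilyloxy)-5,6-epoxy-1-hydroxygermacra-4(15),9,11(13)-trien-12-oate F1. The mixture would be oxidised with Dess–Martin periodinane and NaHCO3 to the macrocyclic enone, methyl (5R,6S,7S,8R,9Z)-8,14-bis(tert-butyldimethylsilyloxy)-5,6-epoxy-1-oxogermacra-4(15),9,11(13)-trien-12-oate F2. Reduction with (S)-2-methyl-CBS-oxazaborolidine and catecholborane at −78 °C (reagent control, alkenyl as the large group) should give 24 alone, and PPTS would then give 25 and 26.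

Step 12. Mismatched double diastereoselection between the Ipc2B reagent and the α-stereocentre of 13, or isomerisation of the chloroallylborane, would erode the C5/C6 configuration and the cis geometry. The fallback sets out from 19 and 13 and returns at 26. An Arbuzov reaction of 19 with P(OEt)3 would give diethyl [2-methylidene-5-(triethylsilyloxy)pentyl]phosphonate F3. Horner–Wadsworth–Emmons olefination of 13 (LiN(SiMe3)2, THF, −78 °C) would give the (5E)-diene ester F4. Shi epoxidation (fructose-derived ketone of the matching hand, KHSO5, buffered) of the trans-disubstituted bond would give the trans-vinyl epoxide F5, and Swern oxidation as in step 13 would give its aldehyde F6. Ni/Cr macrocyclisation would give the ten-membered trans-epoxy alcohol F7. Pd(PPh3)4 (zerovalent palladium) would then close the oxane through the π-allyl complex with net retention at C5 (double inversion) to give 25, which lactonises to 26 with PPTS.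

Step 6. The aldol may give low anti selectivity or the reversed facial sense, the itaconyl double bond may migrate into conjugation under base, or the amine may attack the β-iodo enal.

**Further compounds**

F1 | step 14 | methyl (1S,5R,6S,7S,8R,9Z)-8,14-bis(tert-butyldimethylsilyloxy)-5,6-epoxy-1-hydroxygermacra-4(15),9,11(13)-trien-12-oate | O[C@H]1CCC(=C)[C@H]2O[C@H]2[C@H](C(=C)C(=O)OC)[C@H](O[Si](C)(C)C(C)(C)C)/C=C1/CO[Si](C)(C)C(C)(C)C
F2 | step 14 | methyl (5R,6S,7S,8R,9Z)-8,14-bis(tert-butyldimethylsilyloxy)-5,6-epoxy-1-oxogermacra-4(15),9,11(13)-trien-12-oate | O=C1CCC(=C)[C@H]2O[C@H]2[C@H](C(=C)C(=O)OC)[C@H](O[Si](C)(C)C(C)(C)C)/C=C1/CO[Si](C)(C)C(C)(C)C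
F3 | step 12 | diethyl [2-methylidene-5-(triethylsilyloxy)pentyl]phosphonate | CCOP(=O)(CC(=C)CCCO[Si](CC)(CC)CC)OCC
F4 | step 12 | (5E,7R,8S,9Z)-diene ester (open chain, C5=C6 trans, target numbering) | CC[Si](CC)(CC)OCCCC(=C)/C=C/[C@H](C(=C)C(=O)OC)[C@H](O[Si](C)(C)C(C)(C)C)/C=C(\I)CO[Si](C)(C)C(C)(C)C
F5 | step 12 | trans-vinyl epoxide, (5S,6S,7S,8S,9Z) in target numbering | CC[Si](CC)(CC)OCCCC(=C)[C@@H]1O[C@H]1[C@H](C(=C)C(=O)OC)[C@H](O[Si](C)(C)C(C)(C)C)/C=C(\I)CO[Si](C)(C)C(C)(C)C
F6 | step 12 | C1 aldehyde of the trans-vinyl epoxide | O=CCCC(=C)[C@@H]1O[C@H]1[C@H](C(=C)C(=O)OC)[C@H](O[Si](C)(C)C(C)(C)C)/C=C(\I)CO[Si](C)(C)C(C)(C)C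
F7 | step 12 | methyl (1R,5S,6S,7S,8R,9Z)-8,14-bis(tert-butyldimethylsilyloxy)-5,6-epoxy-1-hydroxygermacra-4(15),9,11(13)-trien-12-oate (trans-epoxide) | O[C@@H]1CCC(=C)[C@@H]2O[C@H]2[C@H](C(=C)C(=O)OC)[C@H](O[Si](C)(C)C(C)(C)C)/C=C1/CO[Si](C)(C)C(C)(C)C
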